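**Plan**

Numbering (target): ring C1 (alkene carbon carrying the carboxyl carbon C15), C2 (alkene CH), C3 (CH–OBz), C4 (CMe2), C5–C7 (CH2), C8 (epoxide C–Me), C9 (epoxide CH), C10 and C11 (CH2).
Enabling feature: with the epoxide read as a C8=C9 alkene and C3 as a ketone, C2=C1–C11–C10–C9=C8 is a 1,5-diene with one ring-cis (C1=C2) and one ring-trans (C8=C9) alkene in the eleven-membered ring, the pattern left by thermal cycloreversion of a bicyclo[2.2.0]hexane; C2–C8 with the C3 oxygen then form a cycloheptanone ring and C1, C9, C10, C11, C15 a cyclobutene ester.
Retrosynthesis: benzoate, epoxide oxygen, C3–H and ester methyl are removed; the C1=C2 and C8=C9 alkenes are folded back into the C1–C9 and C2–C8 bonds of a 7-4-4 tricyclic keto ester; its C1–C2 and C8–C9 bonds are cut as an enone–cyclobutene [2+2]; C4 with its two methyls is cut as a ring enlargement plus two methylations.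
Forward: both cyclobutanes arise in one photocycloaddition on 3-methylcyclohex-2-en-1-one (the enone ring size on which this union is established); the six-membered ketone is enlarged to seven and gem-dimethylated; flash thermolysis merges the seven-membered ring and the C9–C10–C11–C1 bridge into the eleven-membered ring; the oxirane is closed afterwards.
Stereochemistry: the racemic photoadduct loses all four stereocentres in the cycloreversion, which fixes only the two alkene geometries; C3 is then set by Corey–Bakshi–Shibata reduction and C8/C9 by Shi epoxidation, both under reagent control.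
Key step: step 7

Remark: the tricyclic intermediates are racemic (one enantiomer drawn); in the reduction of the C3 ketone the quaternary C4 is assumed to act as the larger flank, which decides the choice of the (S)-catalyst.

**Route**

Step 1
Reactants: 1 ethyl 1-bromocyclobutane-1-carboxylate
Product: 2 cyclobut-1-ene-1-carboxylic acid
Conditions: KOH (powdered, 4 equiv), toluene, reflux; then aq. HCl, 0 °C
Reagents that add atoms: potassium hydroxide, [K+].[OH-]
Why: Hydroxide effects both E2 dehydrobromination of the tertiary alpha-bromo ester and saponification, the long-established access to this strained acrylic acid; no stereocentre is formed.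

Step 2
Reactants: 2 cyclobut-1-ene-1-carboxylic acid
Product: 3 methyl cyclobut-1-ene-1-carboxylate
Conditions: MeI, K2CO3, DMF, 0 °C → rt; distilled and kept cold with a radical inhibitor
Reagents that add atoms: iodomethane, CI
Why: SN2 O-methylation of the carboxylate under mild carbonate conditions leaves the strained, polymerisable alkene untouched and gives the ester without beta-hydrogens that the later flash thermolysis calls for.

Step 3
Reactants: 3 methyl cyclobut-1-ene-1-carboxylate; 4 3-methylcyclohex-2-en-1-one
Product: 5 racemic cis-anti-cis head-to-head photoadduct (methyl 1-methyl-7-oxotricyclo[4.4.0.0(2,5)]decane-5-carboxylate)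
Conditions: hν (medium-pressure mercury lamp, Pyrex filter), 3 (3 equiv), CH2Cl2, 0 °C; then basic Al2O3; chromatography
Reagents that add atoms: none
Why: Enone–alkene [2+2] photocycloaddition via the enone triplet and a 1,4-diradical is established for this pair of partner classes: the electron-poor cyclobutene ester adds head to head (C1 to the alpha carbon C2, C9 to the beta carbon C8), the four–four fusion is necessarily cis, the six–four fusion is cis directly or after epimerisation at C2 on basic Al2O3, and approach with the cyclobutene methylenes turned away from the six-membered ring gives the anti arrangement, so the four stereocentres are set relative to each other in racemic form.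

Step 4
Reactants: 5 racemic cis-anti-cis head-to-head photoadduct
Product: 7 racemic ring-enlarged keto ester (methyl 1-methyl-6-oxotricyclo[5.4.0.0(8,11)]undecane-8-carboxylate), via alpha-silyl ketone 6 (not isolated)
Conditions: AlMe3 (1.2 equiv), TMSCHN2 (1.5 equiv), CH2Cl2, −78 → −20 °C; then 1 M HCl, THF, rt
Reagents that add atoms: (trimethylsilyl)diazomethane, C[Si](C)(C)C=[N+]=[N-]
Why: Organoaluminium-promoted diazoalkane homologation (a Tiffeneau–Demjanov-type 1,2-shift) inserts one carbon next to the carbonyl, the unhindered C5 methylene migrating rather than the cyclobutyl methine C2 that sits between two quaternary carbons, so the new carbon becomes C4, and dilute acid then removes the silyl group without affecting the four existing stereocentres.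

Step 5
Reactants: 7 racemic ring-enlarged keto ester
Product: 8 racemic C4-monomethyl keto ester (both C4 epimers)
Conditions: LiN(iPr)2, THF, −78 °C; MeI, −78 → −20 °C
Reagents that add atoms: iodomethane, CI
Why: Kinetic enolate alkylation: LiN(iPr)2 deprotonates the accessible C4 methylene in preference to the shielded C2 methine, and the configuration of the new methyl-bearing carbon is irrelevant because C4 becomes quaternary in the next step.

Step 6
Reactants: 8 racemic C4-monomethyl keto ester
Product: 9 racemic cis-anti-cis tricyclic keto ester (methyl 1,5,5-trimethyl-6-oxotricyclo[5.4.0.0(8,11)]undecane-8-carboxylate)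
Conditions: LiN(iPr)2, THF, −78 °C; MeI, DMPU, −78 → 0 °C
Reagents that add atoms: iodomethane, CI
Why: A second kinetic enolate methylation at the same carbon, assisted by DMPU, completes the gem-dimethyl group, erases the C4 stereocentre and leaves C2 untouched for the same steric reason as before.

Step 7
Reactants: 9 racemic cis-anti-cis tricyclic keto ester
Product: 10 achiral keto dienoate, methyl (1E,8E)-4,4,8-trimethyl-3-oxocycloundeca-1,8-diene-1-carboxylate (target numbering)
Conditions: flash vacuum thermolysis, quartz tube ca. 450 °C, 0.05 mbar, condensate trapped at −78 °C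
Reagents that add atoms: none
Why: The strained central C1–C9 bond of the bicyclo[2.2.0]hexane unit homolyses to a cyclohexane-1,4-diyl (ester-stabilised tertiary radical at C1, secondary radical at C9) that relaxes from boat to chair and then fragments across C2–C8, so that in sum the C1–C9 and C2–C8 bonds are cleaved and the C1=C2 and C8=C9 double bonds are formed (net retro-[2+2]). The closest known reaction is the thermal cycloreversion of cis-anti-cis cyclohexenone–cyclobutenecarboxylate photoadducts to cis,trans-cyclodeca-1,5-dienes, of which this substrate is the one-carbon ring homologue. No ring is closed by bond formation: the eleven-membered ring arises by fragmentation, the loss of the two shared bonds merging the seven-membered ring with the four-carbon bridge C9–C10–C11–C1. No stereocentre is created and all four of 9 are destroyed, so racemic 9 gives achiral 10; the alkene geometries follow from the chair diyl, in which the cis ring fusion puts C7 equatorial and C3 axial (the arrangement that avoids allylic strain between C3 and the ester on the planar C1 radical), which leads to the ring-trans (E) C8=C9 alkene and the ring-cis C1=C2 alkene with the ester trans to the ketone. The step needs cleavage across C2–C8 and not C10–C11 and survival of the 1,5-diene against Cope rearrangement: C2–C8 is the weaker, more substituted bond and its cleavage gives a trisubstituted and a doubly conjugated alkene, very short contact at high temperature favours the entropically easy fragmentation over the ordered Cope transition state, and the doubly activated C1=C2 alkene can in any case settle into its more stable ester-trans-to-acyl geometry.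

Step 8
Reactants: 10 achiral keto dienoate
Product: 11 methyl (1E,3R,8E)-3-hydroxy-4,4,8-trimethylcycloundeca-1,8-diene-1-carboxylate
Conditions: (S)-2-methyl-CBS-oxazaborolidine (20 mol%), catecholborane, toluene, −78 °C; then H2O, aq. NaHCO3
Reagents that add atoms: none
Why: Corey–Bakshi–Shibata reduction is 1,2-selective for enones at −78 °C and leaves ester and isolated alkene alone; with the quaternary C4 as the large flank the (S)-oxazaborolidine–borane complex delivers hydride to the Si face of C3 and sets the (R)-carbinol, and the ester trans to C3 cannot lactonise.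

Step 9
Reactants: 11 methyl (1E,3R,8E)-3-hydroxy-4,4,8-trimethylcycloundeca-1,8-diene-1-carboxylate
Product: 12 methyl (1E,3R,8R,9R)-8,9-epoxy-3-hydroxy-4,4,8-trimethylcycloundec-1-ene-1-carboxylate
Conditions: D-fructose-derived Shi ketone (30 mol%), KHSO5 (as Oxone), K2CO3, Bu4NHSO4, aq. Na2B4O7 buffer (pH 10.5), MeCN–CH2(OMe)2, 0 °C
Reagents that add atoms: potassium peroxymonosulfate (KHSO5), [K+].[O-]S(=O)(=O)OO
Why: Shi epoxidation: the chiral dioxirane attacks only the electron-rich trisubstituted C8=C9 alkene (the ester-conjugated C1=C2 alkene is inert to electrophilic oxygen) through the spiro transition state that turns E-trisubstituted alkenes into (R,R)-epoxides with the D-fructose-derived ketone, the two alkene faces being offered by interconverting ring conformers, so C8 and C9 are set by the reagent and any (3S)-alcohol carried along becomes a separable diastereomer.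

Step 10
Reactants: 12 methyl (1E,3R,8R,9R)-8,9-epoxy-3-hydroxy-4,4,8-trimethylcycloundec-1-ene-1-carboxylate
Product: 13 (1E,3R,8R,9R)-8,9-epoxy-3-hydroxy-4,4,8-trimethylcycloundec-1-ene-1-carboxylic acid
Conditions: LiOH·H2O, THF–MeOH–H2O, rt → 40 °C; then AcOH to pH 5, 0 °C
Reagents that add atoms: lithium hydroxide, [Li+].[OH-]
Why: Saponification of the methyl ester with LiOH (acyl–oxygen cleavage) is compatible with the base-stable trisubstituted oxirane and the free alcohol, and acidification only to pH 5 with acetic acid keeps the epoxide closed; no stereocentre is touched.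

Step 11
Reactants: 13 (1E,3R,8R,9R)-8,9-epoxy-3-hydroxy-4,4,8-trimethylcycloundec-1-ene-1-carboxylic acid
Product: 15 target acid (1E,3R,8R,9R)-3-benzoyloxy-8,9-epoxy-4,4,8-trimethylcycloundec-1-ene-1-carboxylic acid, via mixed anhydride 14 (not isolated)
Conditions: Bz2O (3 equiv), Et3N, DMAP, CH2Cl2, rt; then THF–aq. NaHCO3, rt; acidified to pH 5
Reagents that add atoms: benzoic anhydride, O=C(OC(=O)c1ccccc1)c1ccccc1; water, O (hydrolysis of 14)
Why: DMAP-catalysed acyl transfer from chloride-free benzoic anhydride esterifies the hindered allylic alcohol with retention at C3 under basic conditions that spare the epoxide, the carboxyl group passing through its mixed benzoic anhydride, which bicarbonate hydrolysis returns to the free acid.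

**Compound list**

1 | ethyl 1-bromocyclobutane-1-carboxylate | CCOC(=O)C1(Br)CCC1 | starting material
2 | cyclobut-1-ene-1-carboxylic acid | OC(=O)C1=CCC1 | intermediate
3 | methyl cyclobut-1-ene-1-carboxylate | COC(=O)C1=CCC1 | intermediate
4 | 3-methylcyclohex-2-en-1-one | CC1=CC(=O)CCC1 | starting material
5 | racemic cis-anti-cis head-to-head photoadduct, methyl 1-methyl-7-oxotricyclo[4.4.0.0(2,5)]decane-5-carboxylate (one enantiomer drawn) | COC(=O)[C@]12CC[C@H]1[C@]3(C)CCCC(=O)[C@H]23 | intermediate
6 | alpha-silyl ketone, ring-enlarged keto ester carrying Me3Si on C4 (racemic, C4 unassigned, not isolated) | COC(=O)[C@]12CC[C@H]1[C@]3(C)CCCC([Si](C)(C)C)C(=O)[C@H]23 | intermediate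
7 | racemic ring-enlarged keto ester, methyl 1-methyl-6-oxotricyclo[5.4.0.0(8,11)]undecane-8-carboxylate | COC(=O)[C@]12CC[C@H]1[C@]3(C)CCCCC(=O)[C@H]23 | intermediate
8 | racemic C4-monomethyl keto ester (both C4 epimers), methyl 1,5-dimethyl-6-oxotricyclo[5.4.0.0(8,11)]undecane-8-carboxylate | COC(=O)[C@]12CC[C@H]1[C@]3(C)CCCC(C)C(=O)[C@H]23 | intermediate
9 | racemic cis-anti-cis tricyclic keto ester, methyl 1,5,5-trimethyl-6-oxotricyclo[5.4.0.0(8,11)]undecane-8-carboxylate (precursor of the key step) | COC(=O)[C@]12CC[C@H]1[C@]3(C)CCCC(C)(C)C(=O)[C@H]23 | intermediate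
10 | achiral keto dienoate, methyl (1E,8E)-4,4,8-trimethyl-3-oxocycloundeca-1,8-diene-1-carboxylate (product of the key step) | CC1(C)CCC/C(C)=C/CC/C(C(=O)OC)=C\C1=O | intermediate
11 | methyl (1E,3R,8E)-3-hydroxy-4,4,8-trimethylcycloundeca-1,8-diene-1-carboxylate | CC1(C)CCC/C(C)=C/CC/C(C(=O)OC)=C\[C@H]1O | intermediate
12 | methyl (1E,3R,8R,9R)-8,9-epoxy-3-hydroxy-4,4,8-trimethylcycloundec-1-ene-1-carboxylate | CC1(C)CCC[C@@]2(C)O[C@@H]2CC/C(C(=O)OC)=C\[C@H]1O | intermediate
13 | (1E,3R,8R,9R)-8,9-epoxy-3-hydroxy-4,4,8-trimethylcycloundec-1-ene-1-carboxylic acid | CC1(C)CCC[C@@]2(C)O[C@@H]2CC/C(C(=O)O)=C\[C@H]1O | intermediate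
14 | mixed benzoic anhydride of the 3-O-benzoyl acid (not isolated) | CC1(C)CCC[C@@]2(C)O[C@@H]2CC/C(C(=O)OC(=O)c3ccccc3)=C\[C@H]1OC(=O)c1ccccc1 | intermediate
15 | (1E,3R,8R,9R)-3-benzoyloxy-8,9-epoxy-4,4,8-trimethylcycloundec-1-ene-1-carboxylic acid (CNP0377917.1) | CC1(C)CCC[C@@]2(C)O[C@@H]2CC/C(C(=O)O)=C\[C@H]1OC(=O)c1ccccc1 | target

**Step count**

Total: 11 steps. Longest linear sequence: 11 steps (1 → 15); 9 steps from 4.

**Steps most likely to fail**

1. Step 7 (cycloreversion). What may go wrong: the 1,5-diene reacts on in the hot zone (Cope ring contraction to a divinylcycloheptanone), the diyl fragments across C10–C11 instead of C2–C8, or the cis-gamma-hydrogen enone enolises thermally. Fallback, from 9 back to 10: the opening would be run at the alcohol oxidation level, where the ring-opened product is no ene-dione and solution thermolysis at lower temperature is established for this class of adducts. NaBH4 (MeOH, 0 °C) should reduce 9 to the racemic alcohol F1 (C3 configuration immaterial). Et3SiOTf and 2,6-lutidine would give the triethylsilyl ether F2, which blocks lactonisation onto the neighbouring ester. Brief heating of F2 in degassed toluene in a base-washed sealed tube at about 200 °C should open it to the racemic silyloxy dienoate F3. Bu4NF in THF would free the racemic allylic alcohol F4, and Dess–Martin periodinane (CH2Cl2, NaHCO3, rt) would oxidise F4 to 10.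

2. Step 8 (asymmetric reduction). What may go wrong: poor or inverted facial discrimination, because the two flanks of the ketone (quaternary carbon and cis-substituted alkenyl group) are of similar effective size, and competing conjugate reduction. Fallback, from 10 back to 12: absolute control would be left to the epoxidation alone and C3 sorted by separation of diastereomers. Luche reduction (NaBH4, CeCl3·7H2O, MeOH, −40 °C) would convert 10 into the racemic alcohol F5 (the same compound as F4). Shi epoxidation as in step 9 should turn both enantiomers into (8R,9R)-epoxides, that is 12 and its (3S)-diastereomer F6, to be separated on silica. F6 would be recycled by Dess–Martin oxidation to the epoxy ketone F7 and renewed Luche reduction.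

3. Step 4 (one-carbon ring enlargement). What may go wrong: migration of C2 instead of the methylene (wrong regioisomer) or repeated insertion. Fallback, from 5 back to 7: the carbon would be inserted by the Ito–Saegusa ring enlargement, whose regiochemistry is fixed by kinetic enolisation. LiN(iPr)2 and Me3SiCl (THF, −78 °C) should give the trimethylsilyl enol ether F8 on the methylene side. Furukawa cyclopropanation (ZnEt2, CH2I2, CH2Cl2) would give the siloxycyclopropane F9, which FeCl3 in DMF should open oxidatively to the ring-enlarged beta-chloro ketone F10. NaOAc in MeOH would eliminate HCl to the ring-enlarged enone F11, and hydrogenation (H2, Pd/C, EtOAc) would give 7.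

**Further compounds**

F1 | step 7 | racemic tricyclic alcohol from reduction of 9 (C3 unassigned) | COC(=O)[C@]12CC[C@H]1[C@]3(C)CCCC(C)(C)C(O)[C@H]23
F2 | step 7 | triethylsilyl ether of F1 | COC(=O)[C@]12CC[C@H]1[C@]3(C)CCCC(C)(C)C(O[Si](CC)(CC)CC)[C@H]23
F3 | step 7 | racemic methyl (1E,8E)-4,4,8-trimethyl-3-(triethylsilyloxy)cycloundeca-1,8-diene-1-carboxylate | CC1(C)CCC/C(C)=C/CC/C(C(=O)OC)=C\C1O[Si](CC)(CC)CC
F4 | step 7 | racemic methyl (1E,8E)-3-hydroxy-4,4,8-trimethylcycloundeca-1,8-diene-1-carboxylate | CC1(C)CCC/C(C)=C/CC/C(C(=O)OC)=C\C1O
F5 | step 8 | racemic methyl (1E,8E)-3-hydroxy-4,4,8-trimethylcycloundeca-1,8-diene-1-carboxylate (identical with F4) | CC1(C)CCC/C(C)=C/CC/C(C(=O)OC)=C\C1O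
F6 | step 8 | methyl (1E,3S,8R,9R)-8,9-epoxy-3-hydroxy-4,4,8-trimethylcycloundec-1-ene-1-carboxylate | CC1(C)CCC[C@@]2(C)O[C@@H]2CC/C(C(=O)OC)=C\[C@@H]1O
F7 | step 8 | methyl (1E,8R,9R)-8,9-epoxy-4,4,8-trimethyl-3-oxocycloundec-1-ene-1-carboxylate | CC1(C)CCC[C@@]2(C)O[C@@H]2CC/C(C(=O)OC)=C\C1=O
F8 | step 4 | trimethylsilyl enol ether of 5 (C3=C5 enol) | COC(=O)[C@]12CC[C@H]1[C@]3(C)CCC=C(O[Si](C)(C)C)[C@H]23
F9 | step 4 | siloxycyclopropane from F8 | COC(=O)[C@]12CC[C@H]1[C@]3(C)CCC4CC4(O[Si](C)(C)C)[C@H]23
F10 | step 4 | ring-enlarged beta-chloro ketone | COC(=O)[C@]12CC[C@H]1[C@]3(C)CCC(Cl)CC(=O)[C@H]23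
F11 | step 4 | ring-enlarged enone (C4=C5) | COC(=O)[C@]12CC[C@H]1[C@]3(C)CCC=CC(=O)[C@H]23
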